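The runs stem from a simulated flask for substances that don't exist; noise was put on by code.

Late in the two earlier runs G is still falling, but more slowly, so for summer and dusk we need a number that can be carried past the last reading.

common to all: G 10 mM

|  | D | L | remark | time |
|---|---|---|---|---|
| north-east | 21 mM | 0.50 mM | run made earlier |  |
| east | 30 mM | 0.50 mM | run made earlier |  |
| summer | 15.0 mM | 0.500 mM |  | 8.0 h |
| dusk | 20.0 mM | 0.500 mM |  | 8.0 h |

| run | time / h | G / % | E / % |
|---|---|---|---|
| north-east | 0.333 | 94.9 | 3.6 |
| north-east | 0.833 | 90.5 | 8.3 |
| north-east | 1.50 | 82.8 | 14.8 |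
| north-east | 2.50 | 73.4 | 21.7 |
| north-east | 3.00 | 70.6 | 25.4 |
| north-east | 4.00 | 64.8 | 30.8 |
| north-east | 6.00 | 55.3 | 40.5 |
| east | 0.417 | 92.9 | 7.1 |
| east | 0.667 | 89.2 | 9.5 |
| east | 1.00 | 83.3 | 14.6 |
| east | 1.50 | 76.7 | 22.2 |
| east | 2.50 | 66.2 | 30.7 |
| east | 4.00 | 54.3 | 42.0 |
| east | 6.00 | 43.0 | 52.3 |

(standard deviation of a reading: 0.5 percentage points)

1. part of the G that has reacted at the end, summer
2. part of the G that has reacted at the end, dusk
3. what raising the concentration of D from its lowest to its highest value here does to the part of the G that has reacted (changes below 5 percentage points count as none) (it rises / it falls / no change)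



We work with the fractions left and count D lost as equal to G lost. Our clock, the integrated second-order law, is the logarithm of D's fraction left over G's fraction left, divided by the difference of the two charges. At 6.00 h the north-east run reads 0.0321 mM⁻¹ and the east run 0.0317 mM⁻¹, so one clock serves both charges of D.

But it slows. At 4.00 h the two runs average 0.0225 mM⁻¹, and the stretch after that gains 0.00936 mM⁻¹, less per hour than the stretch before it. Adding that gain once more gives the clock at the end of the run, 0.0412 mM⁻¹, which errs high if the slowing goes on.

Turned back into fractions with each flask's difference of charges, it gives 40.7% of G reacted in summer and 50.5% in dusk, a rise of 9.8 percentage points.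

The forecast gives 40% and 49.5%, slightly less than ours, says of the part reacted as D is raised that it rises, and says of the slowing “it looks time-driven”.

    G + D → X + E (k = 5.58 L mol⁻¹ h⁻¹)
    D + X ⇌ Z, settled at all times (K = 56000 L mol⁻¹)
    G + L → J (k = 58.0 L mol⁻¹ h⁻¹)

The flasks give 41.3% in summer and 50.5% in dusk, so it rises, by 9.3 points. Summer ends with 51.5% of its D free, less than the 59% of its G still there, with 3.63 mM of Z standing. For the flask like summer but with 60 mM of D, the clock of 0.0412 mM⁻¹ leaves 10.8% of G, and that flask ends with 10.8%.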